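**Retrosynthetic overview**
1. The last C–C bond is C1(carbinol)–C4(butenolide): target ⇒ β,γ-unsaturated aldehyde + 4-bromofuran-2(5H)-one. Butenolide C4, normally the electrophilic Michael carbon, is made nucleophilic as an alkenylchromium (β-acylvinyl anion, an unsaturated homoenolate) and added to the electrophilic aldehyde carbon under asymmetric Ni/Cr catalysis. This one step sets 1R and brings in the intact butenolide.
2. Aldehyde ⇒ (3Z)-homoallylic alcohol ⇒ Z-selective Wittig olefination of an α-silyloxy ketone with a γ-oxido ylide.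
3. Ketone ⇒ homoallylic Grignard reagent + glycolic Weinreb amide; the (E)-homoallylic bromide ⇒ dihydro-β-ionone via methyl ketone → alkyne, Zr-catalysed carboalumination and ethylene oxide opening (7E).
4. Rings: none is formed. Ring A (trimethylcyclohexene) comes intact from dihydro-β-ionone and ring B (butenolide) intact from 4-bromofuran-2(5H)-one.

Assumption: compounds 1, 9, 12 and 16 are taken as catalogue chemicals.
Assumption: the facial sense of the oxazoline–sulfonamide ligand in step 7 is not known for this substrate; it is checked once by Mosher ester analysis and the antipodal ligand is used if the sense is reversed.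

**Step 1**
Reactants: 1 dihydro-β-ionone [4-(2,6,6-trimethylcyclohex-1-en-1-yl)butan-2-one]
Product: 4 2-(but-3-yn-1-yl)-1,3,3-trimethylcyclohex-1-ene, via lithium enolate 2 (not isolated), via enol diethyl phosphate 3 (not isolated)
Conditions: LiN(i-Pr)2 (1.05 equiv), THF, −78 °C; ClP(O)(OEt)2 (1.1 equiv), −78 °C → rt; LiN(i-Pr)2 (2.3 equiv), −78 °C → rt; H2O
Reagents that add atoms: none
Why: Negishi methyl-ketone-to-alkyne synthesis: kinetic deprotonation at CH3, O-phosphorylation of the enolate and base-induced elimination of diethyl phosphate from the terminal enol phosphate give the acetylide; no stereocenter is involved.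

**Step 2**
Reactants: 4 2-(but-3-yn-1-yl)-1,3,3-trimethylcyclohex-1-ene
Product: 7 (3E)-4-methyl-6-(2,6,6-trimethylcyclohex-1-en-1-yl)hex-3-en-1-ol, via alkenyldimethylalane 5 (not isolated), via lithium alkenylbutyldimethylaluminate 6 (not isolated)
Conditions: Me3Al (2.0 equiv), Cp2ZrCl2 (0.25 equiv), CH2Cl2, 0 °C → rt; evaporate volatiles, hexane; n-BuLi (1.0 equiv), −78 → 0 °C; ethylene oxide (3 equiv), THF, −30 → 0 °C; 1 M HCl
Reagents that add atoms: trimethylaluminium C[Al](C)C; ethylene oxide C1CO1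
Why: Negishi zirconium-catalysed carboalumination adds Me and Al syn across the alkyne with Al on the terminal carbon, and the alkenyl group of the derived alanate opens ethylene oxide with retention of geometry, which fixes the 7E trisubstituted alkene (>98:2).

**Step 3**
Reactants: 7 (3E)-4-methyl-6-(2,6,6-trimethylcyclohex-1-en-1-yl)hex-3-en-1-ol
Product: 8 2-[(3E)-6-bromo-3-methylhex-3-en-1-yl]-1,3,3-trimethylcyclohex-1-ene
Conditions: CBr4 (1.2 equiv), PPh3 (1.3 equiv), CH2Cl2, 0 °C
Reagents that add atoms: carbon tetrabromide BrC(Br)(Br)Br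
Why: Appel reaction: neutral SN2 bromination of a primary alcohol that leaves both acid-sensitive alkenes untouched.

**Step 4**
Reactants: 8 2-[(3E)-6-bromo-3-methylhex-3-en-1-yl]-1,3,3-trimethylcyclohex-1-ene; 9 2-[(tert-butyldimethylsilyl)oxy]-N-methoxy-N-methylacetamide
Product: 11 (5E)-1-[(tert-butyldimethylsilyl)oxy]-6-methyl-8-(2,6,6-trimethylcyclohex-1-en-1-yl)oct-5-en-2-one, via homoallylmagnesium bromide 10 (not isolated)
Conditions: Mg turnings (1.5 equiv), THF, rt → 40 °C; then 9 (1.1 equiv), THF, −20 → 0 °C; H2O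
Reagents that add atoms: none
Why: Weinreb ketone synthesis: the primary homoallylic Grignard reagent (E geometry kept, no allylic scrambling) adds only once to the N-methoxy-N-methylamide because the chelated adduct survives until work-up.

**Step 5**
Reactants: 11 (5E)-1-[(tert-butyldimethylsilyl)oxy]-6-methyl-8-(2,6,6-trimethylcyclohex-1-en-1-yl)oct-5-en-2-one; 12 (3-hydroxypropyl)triphenylphosphonium bromide
Product: 14 (3Z,7E)-4-{[(tert-butyldimethylsilyl)oxy]methyl}-8-methyl-10-(2,6,6-trimethylcyclohex-1-en-1-yl)deca-3,7-dien-1-ol, via sodium oxido ylide 13 (not isolated)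
Conditions: 12 (2.0 equiv), NaN(SiMe3)2 (4.0 equiv), THF, 0 °C; then 11, −78 °C → rt; H2O
Reagents that add atoms: none
Why: Wittig olefination in Still's α-alkoxy-ketone mode: non-stabilised ylides add to α-silyloxy ketones so that the CH2OSi group ends cis to the ylide-derived chain (typically ≥10:1), which sets the 3Z alkene; the minor isomer is removed by chromatography.

**Step 6**
Reactants: 14 (3Z,7E)-4-{[(tert-butyldimethylsilyl)oxy]methyl}-8-methyl-10-(2,6,6-trimethylcyclohex-1-en-1-yl)deca-3,7-dien-1-ol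
Product: 15 (3Z,7E)-4-{[(tert-butyldimethylsilyl)oxy]methyl}-8-methyl-10-(2,6,6-trimethylcyclohex-1-en-1-yl)deca-3,7-dienal
Conditions: Dess–Martin periodinane (1.3 equiv), pyridine (4 equiv), CH2Cl2, 0 °C, 30 min; cold filtration through deactivated silica; used at once
Reagents that add atoms: none
Why: Dess–Martin oxidation under pyridine buffer is fast and non-basic, so the β,γ-unsaturated aldehyde is formed without migration of the 3Z alkene into conjugation.

**Step 7**
Reactants: 15 (3Z,7E)-4-{[(tert-butyldimethylsilyl)oxy]methyl}-8-methyl-10-(2,6,6-trimethylcyclohex-1-en-1-yl)deca-3,7-dienal; 16 4-bromofuran-2(5H)-one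
Product: 20 4-[(1R,3Z,7E)-1-hydroxy-4-(hydroxymethyl)-8-methyl-10-(2,6,6-trimethylcyclohex-1-en-1-yl)deca-3,7-dien-1-yl]furan-2(5H)-one, via alkenylnickel bromide 17 (not isolated), via alkenylchromium dichloride 18 (not isolated), via TBS ether 19 (not isolated)
Conditions: 16 (1.8 equiv), CrCl2 (10 mol %), N-[2-((S)-4-isopropyl-4,5-dihydrooxazol-2-yl)-6-methylphenyl]methanesulfonamide (11 mol %), 1,8-bis(dimethylamino)naphthalene (11 mol %), NiCl2(2,9-dimethyl-1,10-phenanthroline) (2 mol %), Mn powder (2 equiv), Cp2ZrCl2 (1.1 equiv), LiCl (2 equiv), MeCN, rt, 16 h; then 1 M aq. HCl–THF (1:4), 0 °C → rt, 2 h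
Reagents that add atoms: none
Why: Proposed new method: zerovalent nickel inserts into the C4–Br bond of 16 and hands the alkenyl group to trivalent chromium held by the chiral sulfonamide ligand; this β-acylvinyl (unsaturated homoenolate) nucleophile joins the normally electrophilic butenolide C4 to the aldehyde carbon of 15 by ligand-controlled Si-face addition, which sets 1R, while the near-neutral medium leaves the β,γ-alkene unconjugated; the closest known reaction type is the catalytic asymmetric Ni/Cr (Nozaki–Hiyama–Kishi) coupling of β-iodoacrylates and alkenyl halides with aliphatic aldehydes, and the acid quench then releases the alcohol from zirconium and cleaves the primary TBS ether in the same flask.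

**Compound list**
1 | dihydro-β-ionone, 4-(2,6,6-trimethylcyclohex-1-en-1-yl)butan-2-one | CC1=C(CCC(C)=O)C(C)(C)CCC1 | starting material
2 | lithium 4-(2,6,6-trimethylcyclohex-1-en-1-yl)but-1-en-2-olate (kinetic enolate) | CC1=C(CCC(=C)O[Li])C(C)(C)CCC1 | intermediate
3 | diethyl 4-(2,6,6-trimethylcyclohex-1-en-1-yl)but-1-en-2-yl phosphate | CC1=C(CCC(=C)OP(=O)(OCC)OCC)C(C)(C)CCC1 | intermediate
4 | 2-(but-3-yn-1-yl)-1,3,3-trimethylcyclohex-1-ene | CC1=C(CCC#C)C(C)(C)CCC1 | intermediate
5 | dimethyl[(1E)-2-methyl-4-(2,6,6-trimethylcyclohex-1-en-1-yl)but-1-en-1-yl]alane | CC1=C(CC/C(C)=C/[Al](C)C)C(C)(C)CCC1 | intermediate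
6 | lithium butyl(dimethyl)[(1E)-2-methyl-4-(2,6,6-trimethylcyclohex-1-en-1-yl)but-1-en-1-yl]aluminate | CC1=C(CC/C(C)=C/[Al-](C)(C)CCCC)C(C)(C)CCC1.[Li+] | intermediate
7 | (3E)-4-methyl-6-(2,6,6-trimethylcyclohex-1-en-1-yl)hex-3-en-1-ol | CC1=C(CC/C(C)=C/CCO)C(C)(C)CCC1 | intermediate
8 | 2-[(3E)-6-bromo-3-methylhex-3-en-1-yl]-1,3,3-trimethylcyclohex-1-ene | CC1=C(CC/C(C)=C/CCBr)C(C)(C)CCC1 | intermediate
9 | 2-[(tert-butyldimethylsilyl)oxy]-N-methoxy-N-methylacetamide | CON(C)C(=O)CO[Si](C)(C)C(C)(C)C | starting material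
10 | [(3E)-4-methyl-6-(2,6,6-trimethylcyclohex-1-en-1-yl)hex-3-en-1-yl]magnesium bromide | CC1=C(CC/C(C)=C/CC[Mg]Br)C(C)(C)CCC1 | intermediate
11 | (5E)-1-[(tert-butyldimethylsilyl)oxy]-6-methyl-8-(2,6,6-trimethylcyclohex-1-en-1-yl)oct-5-en-2-one | CC1=C(CC/C(C)=C/CCC(=O)CO[Si](C)(C)C(C)(C)C)C(C)(C)CCC1 | intermediate
12 | (3-hydroxypropyl)triphenylphosphonium bromide | OCCC[P+](c1ccccc1)(c1ccccc1)c1ccccc1.[Br-] | starting material
13 | sodium 3-(triphenyl-λ5-phosphanylidene)propan-1-olate (γ-oxido ylide) | [Na+].[O-]CCC=P(c1ccccc1)(c1ccccc1)c1ccccc1 | intermediate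
14 | (3Z,7E)-4-{[(tert-butyldimethylsilyl)oxy]methyl}-8-methyl-10-(2,6,6-trimethylcyclohex-1-en-1-yl)deca-3,7-dien-1-ol | CC1=C(CC/C(C)=C/CC/C(=C/CCO)CO[Si](C)(C)C(C)(C)C)C(C)(C)CCC1 | intermediate
15 | (3Z,7E)-4-{[(tert-butyldimethylsilyl)oxy]methyl}-8-methyl-10-(2,6,6-trimethylcyclohex-1-en-1-yl)deca-3,7-dienal | CC1=C(CC/C(C)=C/CC/C(=C/CC=O)CO[Si](C)(C)C(C)(C)C)C(C)(C)CCC1 | intermediate
16 | 4-bromofuran-2(5H)-one | O=C1OCC(Br)=C1 | starting material
17 | (5-oxo-2,5-dihydrofuran-3-yl)nickel bromide (divalent nickel, phenanthroline ligand not drawn) | O=C1OCC([Ni]Br)=C1 | intermediate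
18 | (5-oxo-2,5-dihydrofuran-3-yl)chromium dichloride (trivalent chromium, drawn without the chiral sulfonamide ligand that replaces one chloride) | O=C1OCC([Cr](Cl)Cl)=C1 | intermediate
19 | 4-[(1R,3Z,7E)-4-{[(tert-butyldimethylsilyl)oxy]methyl}-1-hydroxy-8-methyl-10-(2,6,6-trimethylcyclohex-1-en-1-yl)deca-3,7-dien-1-yl]furan-2(5H)-one (held as its zirconocene chloride alkoxide until the quench) | CC1=C(CC/C(C)=C/CC/C(=C/C[C@@H](O)C2=CC(=O)OC2)CO[Si](C)(C)C(C)(C)C)C(C)(C)CCC1 | intermediate
20 | 4-[(1R,3Z,7E)-1-hydroxy-4-(hydroxymethyl)-8-methyl-10-(2,6,6-trimethylcyclohex-1-en-1-yl)deca-3,7-dien-1-yl]furan-2(5H)-one | CC1=C(CC/C(C)=C/CC/C(=C/C[C@@H](O)C2=CC(=O)OC2)CO)C(C)(C)CCC1 | target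

**Totals**
Total step count: 7. Longest linear sequence: 7 steps (1 → 20); compounds 9, 12 and 16 are bought.

**Three steps most likely to fail, with fallbacks**

Step 7 (asymmetric Ni/Cr coupling). The risks are that 16 is reduced or homocoupled instead of transferring to chromium, that 15 slips into conjugation, or that the ee is low. The fallback sets out from 15 and comes back to the route at 19. It makes the same bond with normal polarity, using a furan as masked butenolide. Commercial furan-3-ylboronic acid is transmetallated with Et2Zn (toluene, 60 °C) to ethyl(furan-3-yl)zinc F1. F1 adds to 15 under catalysis by a chiral amino alcohol of the 3-exo-morpholinoisoborneol type, with the ligand enantiomer chosen for the Si face, to give the (1R)-furyl carbinol F2. Photo-oxygenation of the furan (O2, rose bengal, hν, i-Pr2NEt, CH2Cl2, −78 °C) gives the γ-hydroxybutenolide F3. NaBH4 in MeOH followed by acidification reduces the masked aldehyde and closes the butenolide 19, which is desilylated with dilute HCl as in step 7.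

Step 5 (Z-selective Wittig). The risks are that the oxido ylide enolises ketone 11 or that the Z:E ratio is poor. The fallback sets out from 8 (as its Grignard reagent 10) and comes back at 14. It fixes the 3Z alkene by a stereospecific anti-carbomagnesiation, not by a selectivity ratio. Propargyl alcohol is deprotonated with i-PrMgCl to chloromagnesium prop-2-yn-1-olate F4. CuI-catalysed addition of 10 (Et2O–THF, rt) gives the five-membered alkenylmagnesium chelate F5, with the chain on the internal carbon and magnesium cis to the CH2O group. Iodine gives the (Z)-iodo alcohol F6, and TBSCl/imidazole gives the silyl ether F7. t-BuLi (Et2O, −78 °C) gives the alkenyllithium F8, and ethylene oxide opens with retention to 14.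

Step 6 (oxidation to the β,γ-unsaturated aldehyde). The risk is that 15 cannot be made or kept without conjugation. The fallback sets out from 14 and comes back at 19. It removes the aldehyde from the route by turning the carbinol carbon itself into the nucleophile. ClC(O)N(i-Pr)2 and NaH convert 14 into the N,N-diisopropylcarbamate F9. s-BuLi/(−)-sparteine (Et2O, −78 °C) removes the pro-S proton to give the configurationally stable (S)-α-lithio carbamate F10. Furan-3-ylboronic acid pinacol ester traps it with retention as the boronate complex F11. On warming, the furyl group migrates from boron to carbon with inversion and expels the carbamate, giving the secondary boronic ester F12. NaOH/H2O2 oxidation with retention gives the furyl carbinol F2, which is carried through the γ-hydroxybutenolide F3 to 19 as in the first fallback.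

**Further compounds**
F1 | step 7 | ethyl(furan-3-yl)zinc | CC[Zn]c1ccoc1
F2 | step 7 | (1R,3Z,7E)-4-{[(tert-butyldimethylsilyl)oxy]methyl}-1-(furan-3-yl)-8-methyl-10-(2,6,6-trimethylcyclohex-1-en-1-yl)deca-3,7-dien-1-ol | CC1=C(CC/C(C)=C/CC/C(=C/C[C@@H](O)c2ccoc2)CO[Si](C)(C)C(C)(C)C)C(C)(C)CCC1
F3 | step 7 | 4-[(1R,3Z,7E)-4-{[(tert-butyldimethylsilyl)oxy]methyl}-1-hydroxy-8-methyl-10-(2,6,6-trimethylcyclohex-1-en-1-yl)deca-3,7-dien-1-yl]-5-hydroxyfuran-2(5H)-one (both C5 epimers) | CC1=C(CC/C(C)=C/CC/C(=C/C[C@@H](O)C2=CC(=O)OC2O)CO[Si](C)(C)C(C)(C)C)C(C)(C)CCC1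
F4 | step 5 | chloromagnesium prop-2-yn-1-olate | C#CCO[Mg]Cl
F5 | step 5 | 4-[(3E)-4-methyl-6-(2,6,6-trimethylcyclohex-1-en-1-yl)hex-3-en-1-yl]-2,5-dihydro-1,2-oxamagnesole | CC1=C(CC/C(C)=C/CCC2=C[Mg]OC2)C(C)(C)CCC1
F6 | step 5 | (2Z,5E)-2-(iodomethylidene)-6-methyl-8-(2,6,6-trimethylcyclohex-1-en-1-yl)oct-5-en-1-ol | CC1=C(CC/C(C)=C/CC/C(=C/I)CO)C(C)(C)CCC1
F7 | step 5 | tert-butyl{[(2Z,5E)-2-(iodomethylidene)-6-methyl-8-(2,6,6-trimethylcyclohex-1-en-1-yl)oct-5-en-1-yl]oxy}dimethylsilane | CC1=C(CC/C(C)=C/CC/C(=C/I)CO[Si](C)(C)C(C)(C)C)C(C)(C)CCC1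
F8 | step 5 | [(1Z,4E)-2-{[(tert-butyldimethylsilyl)oxy]methyl}-5-methyl-7-(2,6,6-trimethylcyclohex-1-en-1-yl)hepta-1,4-dien-1-yl]lithium | CC1=C(CC/C(C)=C/CC/C(=C/[Li])CO[Si](C)(C)C(C)(C)C)C(C)(C)CCC1
F9 | step 6 | (3Z,7E)-4-{[(tert-butyldimethylsilyl)oxy]methyl}-8-methyl-10-(2,6,6-trimethylcyclohex-1-en-1-yl)deca-3,7-dien-1-yl N,N-diisopropylcarbamate | CC1=C(CC/C(C)=C/CC/C(=C/CCOC(=O)N(C(C)C)C(C)C)CO[Si](C)(C)C(C)(C)C)C(C)(C)CCC1
F10 | step 6 | (1S)-1-lithio derivative of F9 | CC1=C(CC/C(C)=C/CC/C(=C/C[C@H]([Li])OC(=O)N(C(C)C)C(C)C)CO[Si](C)(C)C(C)(C)C)C(C)(C)CCC1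
F11 | step 6 | lithium boronate complex of F10 and furan-3-ylboronic acid pinacol ester | CC1=C(CC/C(C)=C/CC/C(=C/C[C@H]([B-]2(c3ccoc3)OC(C)(C)C(C)(C)O2)OC(=O)N(C(C)C)C(C)C)CO[Si](C)(C)C(C)(C)C)C(C)(C)CCC1.[Li+]
F12 | step 6 | 2-[(1R,3Z,7E)-4-{[(tert-butyldimethylsilyl)oxy]methyl}-1-(furan-3-yl)-8-methyl-10-(2,6,6-trimethylcyclohex-1-en-1-yl)deca-3,7-dien-1-yl]-4,4,5,5-tetramethyl-1,3,2-dioxaborolane | CC1=C(CC/C(C)=C/CC/C(=C/C[C@@H](B2OC(C)(C)C(C)(C)O2)c2ccoc2)CO[Si](C)(C)C(C)(C)C)C(C)(C)CCC1
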